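**Retrosynthetic overview**
- The last C–C bond is C11–C12, made by an sp3–sp3 Suzuki coupling of a left decalin allyl chloride (rings A/B) with a right primary alkylborane (ring B' fused to a pyran).
- The diosphenol comes last, from the doubly allylic C7 methylene (allylic oxidation, epoxidation, acid); the oxepanone comes just before it, by one-carbon ring expansion of a pyran-3-one.
- Left half: (R)-Hajos–Parrish ketone (ring A and quaternary C10), then diazoethane ring expansion of its cyclopentanone to the 8-methylcyclohexanone ring B, then gem-dimethylation.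
- Right half: prenylated 2-methylcyclopentane-1,3-dione, Shi epoxide, a new reductive epoxide–ketone cyclisation (pyran ring, C5' and C10'), then the same diazoethane ring expansion (ring B').
- Ring order: left A, then B (5→6); right pyran, then B' (5→6); oxepane (6→7) after the union.

Assumption: terpenoid locants are used (left decalin C1–C10, linker C9–C11–C12–C9', right half primed, ring oxygen between C4' and C5'); telescoped operations with non-isolated intermediates count as one step, and a centre whose configuration does not matter is left undefined in the SMILES.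

**Route**

Step 1
Reactants: 1 2-methylcyclopentane-1,3-dione; 2 methyl vinyl ketone
Product: 5 (7aR)-7a-methyl-2,3,7,7a-tetrahydro-1H-indene-1,5(6H)-dione ((R)-Hajos–Parrish ketone), via triketone 3 (not isolated), via ketol 4 (not isolated)
Conditions: AcOH (cat.), H2O, 70 °C; then D-proline (3 mol%), DMF, 16 °C; then H2SO4 (cat.), 95 °C
Reagents that add atoms: none
Why: Michael addition followed by the Hajos–Parrish–Eder–Sauer–Wiechert aldol condensation; the D-proline enamine attacks one of the two enantiotopic ring carbonyls and so sets the quaternary carbon (later C10) as R, the mirror image of the classical L-proline result.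

Step 2
Reactants: 5 (R)-Hajos–Parrish ketone
Product: 6 (8aR)-2,8a-dimethyl-3,4,8,8a-tetrahydronaphthalene-1,6(2H,7H)-dione (C2 epimers)
Conditions: CH3CHN2 (Et2O), Sc(OTf)3 (10 mol%), CH2Cl2, −78 °C
Reagents that add atoms: diazoethane CC=[N+]=[N-]
Why: Lewis-acid-catalysed diazoalkane homologation (Tiffeneau–Demjanov-type ring expansion by 1,2-alkyl shift); the enone carbonyl is inert and the ring CH2 migrates rather than the quaternary carbon, so the new CH(CH3) is C8 next to the C9 carbonyl, and its configuration is irrelevant because C8 later becomes sp2.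

Step 3
Reactants: 6 ring-expanded enedione
Product: 7 (8aR)-2,5,5,8a-tetramethyl-3,7,8,8a-tetrahydronaphthalene-1,6(2H,5H)-dione (C2 epimers)
Conditions: KOtBu (2.3 equiv), MeI (5 equiv), tBuOH/THF, 0 °C
Reagents that add atoms: iodomethane CI
Why: classical deconjugative gem-dimethylation of a 4-en-3-one through its extended dienolate gives the 4,4-dimethyl-5-ene; the tertiary C8–H between the C9 carbonyl and the quaternary carbon is too hindered to be enolised and alkylated at this base loading.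

Step 4
Reactants: 7 gem-dimethyl dione
Product: 8 (8aR)-6,6-ethylenedioxy-2,5,5,8a-tetramethyl-3,5,6,7,8,8a-hexahydronaphthalen-1(2H)-one (C2 epimers)
Conditions: HOCH2CH2OH, TsOH (cat.), benzene, reflux (Dean–Stark)
Reagents that add atoms: ethane-1,2-diol OCCO
Why: acid-catalysed ketalisation is selective for the C3 ketone, which has one unhindered flank, over the C9 ketone flanked by a quaternary and a tertiary carbon.

Step 5
Reactants: 8 keto ketal
Product: 9 (8aS)-6,6-ethylenedioxy-2,5,5,8a-tetramethyl-1-methylidene-1,2,3,5,6,7,8,8a-octahydronaphthalene (C2 epimers; same spatial arrangement at C8a as in 5)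
Conditions: Ph3PCH3Br, KOtBu, toluene, 100 °C
Reagents that add atoms: methyltriphenylphosphonium bromide C[P+](c1ccccc1)(c1ccccc1)c1ccccc1.[Br-]
Why: Wittig methylenation under the forcing conditions used for hindered ketones; the ketal masks the only other carbonyl.

Step 6
Reactants: 9 exocyclic alkene
Product: 10 (8aR)-1-(chloromethyl)-6,6-ethylenedioxy-2,5,5,8a-tetramethyl-3,5,6,7,8,8a-hexahydronaphthalene
Conditions: Ca(OCl)2, CO2 (s), CH2Cl2/H2O, 0 °C
Reagents that add atoms: calcium hypochlorite [Ca+2].[O-]Cl.[O-]Cl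
Why: ene-type allylic chlorination by HOCl puts Cl on the terminal CH2 and removes the only allylic hydrogen (C8–H), moving the double bond into the ring as the tetrasubstituted C8=C9 alkene; the 5-ene has no hydrogen on its neighbours C4 and C10 and is shielded by them.

Step 7
Reactants: 1 2-methylcyclopentane-1,3-dione; 11 prenyl bromide (1-bromo-3-methylbut-2-ene)
Product: 12 2-methyl-2-(3-methylbut-2-en-1-yl)cyclopentane-1,3-dione
Conditions: NaOH (1 M aq), Bu4NI (cat.), rt
Reagents that add atoms: none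
Why: C-alkylation of the cyclic 1,3-dione enolate with an allylic bromide gives the prochiral 2,2-disubstituted dione.

Step 8
Reactants: 12 prenyl dione
Product: 13 2-{[(2R)-3,3-dimethyloxiran-2-yl]methyl}-2-methylcyclopentane-1,3-dione
Conditions: D-fructose-derived Shi ketone (30 mol%), KHSO5 (as 2KHSO5·KHSO4·K2SO4), K2CO3, Bu4NHSO4 (cat.), MeCN/(MeO)2CH2, aq Na2B4O7 buffer, 0 °C
Reagents that add atoms: potassium peroxymonosulfate [K+].[O-]S(=O)(=O)OO
Why: Shi asymmetric epoxidation of the trisubstituted alkene (chiral dioxirane, spiro transition state) gives the (R)-epoxide; the ketones survive the short, cold, buffered reaction.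

Step 9
Reactants: 13 (R)-epoxy dione
Product: 15 (3R,4aS,7aR)-2,2,4a-trimethyl-3-(triethylsilyloxy)hexahydrocyclopenta[b]pyran-5(2H)-one (trans-fused), via oxocarbenium triflate 14 (not isolated)
Conditions: Et3SiOTf (10 mol%), Et3SiH (1.5 equiv), CH2Cl2, −78 → −40 °C
Reagents that add atoms: triethylsilane CC[SiH](CC)CC
Why: Proposed new method: a silyl-triflate-catalysed reductive epoxide–ketone cyclisation that desymmetrises the 2,2-disubstituted 1,3-dione; Et3SiOTf silylates the epoxide oxygen, one ring carbonyl oxygen opens the epoxide at its tertiary carbon through a six-membered chair with the C3'–OSiEt3 group equatorial (attack by the other carbonyl would put it 1,3-diaxial to the angular methyl), so the (R)-epoxide centre selects the carbonyl and fixes C10'; Et3SiH then reduces the cyclic oxocarbenium ion axially, anti to the angular methyl, which sets 5'-H (trans fusion) and regenerates Et3SiOTf; the closest known chemistry is the Lewis-acid epoxide–carbonyl cyclisation to bicyclic ketals and the Et3SiH reduction of cyclic oxocarbenium ions in reductive etherification.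

Step 10
Reactants: 15 bicyclic cyclopentanone
Product: 16 (3R,4aS,8aR)-2,2,4a,6-tetramethyl-3-(triethylsilyloxy)octahydro-5H-chromen-5-one (C6 epimers; C6 is C8')
Conditions: CH3CHN2 (Et2O), Sc(OTf)3 (10 mol%), CH2Cl2, −78 → −40 °C
Reagents that add atoms: diazoethane CC=[N+]=[N-]
Why: the same diazoalkane ring expansion as in step 2, on the only ketone; the CH2 migrates in preference to the quaternary carbon, turning the cyclopentanone into the 2-methylcyclohexanone ring B' with C8' next to the C9' carbonyl (C8' is set later).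

Step 11
Reactants: 16 ring-expanded ketone
Product: 17 (3R,4aS,8aR)-2,2,4a,6-tetramethyl-3-(triethylsilyloxy)-2,3,4,4a,8,8a-hexahydro-5H-chromen-5-one
Conditions: IBX (2.5 equiv), DMSO/fluorobenzene, 65 °C
Reagents that add atoms: none
Why: IBX dehydrogenation of a ketone to the enone; the ketone can only enolise toward C8', so only the 7'-en-9'-one forms.

Step 12
Reactants: 17 enone
Product: 18 (3R,4aR,8aR)-2,2,4a,6-tetramethyl-5-methylidene-3-(triethylsilyloxy)-3,4,4a,5,8,8a-hexahydro-2H-chromene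
Conditions: Ph3PCH3Br, KOtBu, toluene, 80 °C
Reagents that add atoms: methyltriphenylphosphonium bromide C[P+](c1ccccc1)(c1ccccc1)c1ccccc1.[Br-]
Why: Wittig methylenation of the only carbonyl gives the exocyclic 1,3-diene.

Step 13
Reactants: 18 right-hand diene; 10 left-hand allyl chloride
Product: 20 (3R,4aR,5S,8aR)-5-{2-[(8aS)-6,6-ethylenedioxy-2,5,5,8a-tetramethyl-3,5,6,7,8,8a-hexahydronaphthalen-1-yl]ethyl}-2,2,4a,6-tetramethyl-3-(triethylsilyloxy)-3,4,4a,5,8,8a-hexahydro-2H-chromene, via alkylborane 19 (not isolated)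
Conditions: 9-BBN, THF, 0 °C → rt; then 10, Pd(OAc)2 (5 mol%), PCy3 (10 mol%), K3PO4·H2O, THF, 40 °C
Reagents that add atoms: none
Why: 9-BBN adds to the terminal CH2 from the face anti to the angular 10'-methyl, which sets 9'-H on that face, and the B-alkyl Suzuki–Miyaura coupling of the primary alkylborane with the allyl chloride through a pi-allylpalladium bonds the unhindered CH2 terminus to form C11–C12.

Step 14
Reactants: 20 coupled triene
Product: 21 (3R,4aR,5S,6S,8aR)-5-{2-[(8aS)-6,6-ethylenedioxy-2,5,5,8a-tetramethyl-3,5,6,7,8,8a-hexahydronaphthalen-1-yl]ethyl}-2,2,4a,6-tetramethyl-3-(triethylsilyloxy)octahydro-2H-chromene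
Conditions: H2 (1 atm), PtO2 (5 mol%), EtOAc, rt
Reagents that add atoms: none
Why: heterogeneous hydrogenation adds H2 to the trisubstituted 7'-ene from the face anti to the axial 10'-methyl (as in 7-ene drimane and labdane systems), which gives the axial 8'-methyl syn to it; the tetrasubstituted 8-ene and the 5-ene between two quaternary carbons do not react.

Step 15
Reactants: 21 silyl ether
Product: 22 (3R,4aR,5S,6S,8aR)-5-{2-[(8aS)-6,6-ethylenedioxy-2,5,5,8a-tetramethyl-3,5,6,7,8,8a-hexahydronaphthalen-1-yl]ethyl}-2,2,4a,6-tetramethyloctahydro-2H-chromen-3-ol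
Conditions: HF·pyridine, pyridine, THF, 0 °C
Reagents that add atoms: none
Why: fluoride cleavage of the triethylsilyl ether under pyridine buffering leaves the ketal intact.

Step 16
Reactants: 22 pyranol
Product: 23 (4aR,5S,6S,8aR)-5-{2-[(8aS)-6,6-ethylenedioxy-2,5,5,8a-tetramethyl-3,5,6,7,8,8a-hexahydronaphthalen-1-yl]ethyl}-2,2,4a,6-tetramethylhexahydro-2H-chromen-3(4H)-one
Conditions: (n-Pr)4N[RuO4] (5 mol%), NMO, 4 Å MS, CH2Cl2, rt
Reagents that add atoms: none
Why: Ley–Griffith oxidation of the hindered secondary alcohol under neutral conditions gives the pyran-3-one.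

Step 17
Reactants: 23 pyran-3-one
Product: 25 (5aR,6S,7S,9aR)-6-{2-[(8aS)-6,6-ethylenedioxy-2,5,5,8a-tetramethyl-3,5,6,7,8,8a-hexahydronaphthalen-1-yl]ethyl}-2,2,5a,7-tetramethyloctahydro-1-benzoxepin-3(2H)-one, via alpha-silyl ketone 24 (not isolated)
Conditions: Me3SiCHN2, Sc(OTf)3 (10 mol%), CH2Cl2, −40 → 0 °C; then K2CO3 (cat.), MeOH
Reagents that add atoms: trimethylsilyldiazomethane C[Si](C)(C)C=[N+]=[N-]
Why: diazoalkane ring expansion of a tetrahydropyran-3-one to an oxepan-3-one, as used in polyether synthesis; the C1' methylene migrates, not the oxygen-bearing quaternary C4', the alpha-silyl ketone is protodesilylated in methanol, and the left-hand ketone is protected as its ketal.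

Step 18
Reactants: 25 oxepanone diene
Product: 26 (5aR,6S,7S,9aR)-6-{2-[(8aS)-6,6-ethylenedioxy-2,5,5,8a-tetramethyl-3-oxo-3,5,6,7,8,8a-hexahydronaphthalen-1-yl]ethyl}-2,2,5a,7-tetramethyloctahydro-1-benzoxepin-3(2H)-one
Conditions: Rh2(cap)4 (dirhodium tetracaprolactamate, 1 mol%), tBuOOH (5 equiv), K2CO3 (cat.), CH2Cl2, rt
Reagents that add atoms: tert-butyl hydroperoxide CC(C)(C)OO
Why: dirhodium-catalysed allylic C–H oxidation attacks the doubly allylic C7 methylene, the weakest C–H bond, and gives the cross-conjugated dienone.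

Step 19
Reactants: 26 dienone ketal
Product: 28 CNP0302807.1, (5aR,6S,7S,9aR)-6-{2-[(8aS)-4-hydroxy-2,5,5,8a-tetramethyl-3,6-dioxo-3,5,6,7,8,8a-hexahydronaphthalen-1-yl]ethyl}-2,2,5a,7-tetramethyloctahydro-1-benzoxepin-3(2H)-one, via epoxy ketone 27 (not isolated)
Conditions: H2O2 (30%), NaOH (cat.), MeOH/THF, 0 °C → rt; then aq HCl, THF, 50 °C
Reagents that add atoms: hydrogen peroxide OO; water O
Why: Weitz–Scheffer nucleophilic epoxidation of the less substituted enone bond (C5=C6) from the face anti to the C10 and axial C4 methyls, then acid-catalysed opening at the tertiary C5 with loss of H6 gives the diosphenol, and the same acid hydrolyses the dioxolane to the C3 ketone.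

**Compound list**

1 | 2-methylcyclopentane-1,3-dione | CC1C(=O)CCC1=O | starting material
2 | methyl vinyl ketone (but-3-en-2-one) | CC(=O)C=C | starting material
3 | 2-methyl-2-(3-oxobutyl)cyclopentane-1,3-dione | CC(=O)CCC1(C)C(=O)CCC1=O | intermediate (not isolated)
4 | (3aR,7aR)-3a-hydroxy-7a-methylhexahydro-1H-indene-1,5(4H)-dione, cis-fused ketol | O=C1CC[C@@]2(O)CC(=O)CC[C@@]12C | intermediate (not isolated)
5 | (7aR)-7a-methyl-2,3,7,7a-tetrahydro-1H-indene-1,5(6H)-dione, (R)-Hajos–Parrish ketone | O=C1CCC2=CC(=O)CC[C@@]12C | intermediate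
6 | (8aR)-2,8a-dimethyl-3,4,8,8a-tetrahydronaphthalene-1,6(2H,7H)-dione, C2 epimers | O=C1C(C)CCC2=CC(=O)CC[C@@]12C | intermediate
7 | (8aR)-2,5,5,8a-tetramethyl-3,7,8,8a-tetrahydronaphthalene-1,6(2H,5H)-dione, C2 epimers | O=C1C(C)CC=C2C(C)(C)C(=O)CC[C@@]12C | intermediate
8 | (8aR)-6,6-ethylenedioxy-2,5,5,8a-tetramethyl-3,5,6,7,8,8a-hexahydronaphthalen-1(2H)-one, C2 epimers | O=C1C(C)CC=C2C(C)(C)C3(OCCO3)CC[C@@]12C | intermediate
9 | (8aS)-6,6-ethylenedioxy-2,5,5,8a-tetramethyl-1-methylidene-1,2,3,5,6,7,8,8a-octahydronaphthalene, C2 epimers | C=C1C(C)CC=C2C(C)(C)C3(OCCO3)CC[C@@]12C | intermediate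
10 | (8aR)-1-(chloromethyl)-6,6-ethylenedioxy-2,5,5,8a-tetramethyl-3,5,6,7,8,8a-hexahydronaphthalene | ClCC1=C(C)CC=C2C(C)(C)C3(OCCO3)CC[C@@]12C | intermediate
11 | prenyl bromide (1-bromo-3-methylbut-2-ene) | CC(C)=CCBr | starting material
12 | 2-methyl-2-(3-methylbut-2-en-1-yl)cyclopentane-1,3-dione | CC(C)=CCC1(C)C(=O)CCC1=O | intermediate
13 | 2-{[(2R)-3,3-dimethyloxiran-2-yl]methyl}-2-methylcyclopentane-1,3-dione | CC1(C)O[C@@H]1CC2(C)C(=O)CCC2=O | intermediate
14 | 2,2,4a-trimethyl-5-oxo-3-(triethylsilyloxy)-3,4,4a,5,6,7-hexahydro-2H-cyclopenta[b]pyran-1-ium triflate (3-OSiEt3 anti to 4a-CH3) | O=C1CCC2=[O+]C(C)(C)[C@H](O[Si](CC)(CC)CC)C[C@]12C.[O-]S(=O)(=O)C(F)(F)F | intermediate (not isolated)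
15 | (3R,4aS,7aR)-2,2,4a-trimethyl-3-(triethylsilyloxy)hexahydrocyclopenta[b]pyran-5(2H)-one, trans-fused | O=C1CC[C@H]2OC(C)(C)[C@H](O[Si](CC)(CC)CC)C[C@]12C | intermediate
16 | (3R,4aS,8aR)-2,2,4a,6-tetramethyl-3-(triethylsilyloxy)octahydro-5H-chromen-5-one, C6 epimers | O=C1C(C)CC[C@H]2OC(C)(C)[C@H](O[Si](CC)(CC)CC)C[C@]12C | intermediate
17 | (3R,4aS,8aR)-2,2,4a,6-tetramethyl-3-(triethylsilyloxy)-2,3,4,4a,8,8a-hexahydro-5H-chromen-5-one | O=C1C(C)=CC[C@H]2OC(C)(C)[C@H](O[Si](CC)(CC)CC)C[C@]12C | intermediate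
18 | (3R,4aR,8aR)-2,2,4a,6-tetramethyl-5-methylidene-3-(triethylsilyloxy)-3,4,4a,5,8,8a-hexahydro-2H-chromene | C=C1C(C)=CC[C@H]2OC(C)(C)[C@H](O[Si](CC)(CC)CC)C[C@]12C | intermediate
19 | 9-{[(3R,4aR,5S,8aR)-2,2,4a,6-tetramethyl-3-(triethylsilyloxy)-3,4,4a,5,8,8a-hexahydro-2H-chromen-5-yl]methyl}-9-borabicyclo[3.3.1]nonane | C(B1C2CCCC1CCC2)[C@H]1C(C)=CC[C@H]2OC(C)(C)[C@H](O[Si](CC)(CC)CC)C[C@]12C | intermediate (not isolated)
20 | (3R,4aR,5S,8aR)-5-{2-[(8aS)-6,6-ethylenedioxy-2,5,5,8a-tetramethyl-3,5,6,7,8,8a-hexahydronaphthalen-1-yl]ethyl}-2,2,4a,6-tetramethyl-3-(triethylsilyloxy)-3,4,4a,5,8,8a-hexahydro-2H-chromene | CC1=C(CC[C@H]4C(C)=CC[C@H]5OC(C)(C)[C@H](O[Si](CC)(CC)CC)C[C@]45C)[C@]2(C)CCC3(OCCO3)C(C)(C)C2=CC1 | intermediate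
21 | (3R,4aR,5S,6S,8aR)-5-{2-[(8aS)-6,6-ethylenedioxy-2,5,5,8a-tetramethyl-3,5,6,7,8,8a-hexahydronaphthalen-1-yl]ethyl}-2,2,4a,6-tetramethyl-3-(triethylsilyloxy)octahydro-2H-chromene | CC1=C(CC[C@H]4[C@@H](C)CC[C@H]5OC(C)(C)[C@H](O[Si](CC)(CC)CC)C[C@]45C)[C@]2(C)CCC3(OCCO3)C(C)(C)C2=CC1 | intermediate
22 | (3R,4aR,5S,6S,8aR)-5-{2-[(8aS)-6,6-ethylenedioxy-2,5,5,8a-tetramethyl-3,5,6,7,8,8a-hexahydronaphthalen-1-yl]ethyl}-2,2,4a,6-tetramethyloctahydro-2H-chromen-3-ol | CC1=C(CC[C@H]4[C@@H](C)CC[C@H]5OC(C)(C)[C@H](O)C[C@]45C)[C@]2(C)CCC3(OCCO3)C(C)(C)C2=CC1 | intermediate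
23 | (4aR,5S,6S,8aR)-5-{2-[(8aS)-6,6-ethylenedioxy-2,5,5,8a-tetramethyl-3,5,6,7,8,8a-hexahydronaphthalen-1-yl]ethyl}-2,2,4a,6-tetramethylhexahydro-2H-chromen-3(4H)-one | CC1=C(CC[C@H]4[C@@H](C)CC[C@H]5OC(C)(C)C(=O)C[C@]45C)[C@]2(C)CCC3(OCCO3)C(C)(C)C2=CC1 | intermediate
24 | 4-(trimethylsilyl) derivative of 25 (silyl on the inserted carbon C2', epimers) | CC1=C(CC[C@H]4[C@@H](C)CC[C@H]5OC(C)(C)C(=O)C([Si](C)(C)C)C[C@]45C)[C@]2(C)CCC3(OCCO3)C(C)(C)C2=CC1 | intermediate (not isolated)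
25 | (5aR,6S,7S,9aR)-6-{2-[(8aS)-6,6-ethylenedioxy-2,5,5,8a-tetramethyl-3,5,6,7,8,8a-hexahydronaphthalen-1-yl]ethyl}-2,2,5a,7-tetramethyloctahydro-1-benzoxepin-3(2H)-one | CC1=C(CC[C@H]4[C@@H](C)CC[C@H]5OC(C)(C)C(=O)CC[C@]45C)[C@]2(C)CCC3(OCCO3)C(C)(C)C2=CC1 | intermediate
26 | (5aR,6S,7S,9aR)-6-{2-[(8aS)-6,6-ethylenedioxy-2,5,5,8a-tetramethyl-3-oxo-3,5,6,7,8,8a-hexahydronaphthalen-1-yl]ethyl}-2,2,5a,7-tetramethyloctahydro-1-benzoxepin-3(2H)-one | CC1=C(CC[C@H]4[C@@H](C)CC[C@H]5OC(C)(C)C(=O)CC[C@]45C)[C@]2(C)CCC3(OCCO3)C(C)(C)C2=CC1=O | intermediate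
27 | 5,6-epoxide of 26 (oxirane oxygen on the face anti to the C10 methyl) | CC1=C(CC[C@H]5[C@@H](C)CC[C@H]6OC(C)(C)C(=O)CC[C@]56C)[C@]2(C)CCC3(OCCO3)C(C)(C)[C@]24O[C@@H]4C1=O | intermediate (not isolated)
28 | CNP0302807.1, (5aR,6S,7S,9aR)-6-{2-[(8aS)-4-hydroxy-2,5,5,8a-tetramethyl-3,6-dioxo-3,5,6,7,8,8a-hexahydronaphthalen-1-yl]ethyl}-2,2,5a,7-tetramethyloctahydro-1-benzoxepin-3(2H)-one | CC1=C(CC[C@H]4[C@@H](C)CC[C@H]5OC(C)(C)C(=O)CC[C@]45C)[C@]2(C)CCC(=O)C(C)(C)C2=C(O)C1=O | target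

**Step count and risks**

Total: 19 steps. Longest linear sequence: 13 steps (steps 7–19 from 1; the left branch, steps 1–6 then 13–19, is equally long).

The three steps most likely to fail:

Step 9 (the proposed new reductive cyclisation). The silylated epoxide may rearrange (Meinwald-type hydride shift) before the carbonyl attacks, or the two carbonyls may be poorly discriminated. The fallback uses known reactions, sets out from 12 and comes back at 15. Baker's-yeast reduction of 12 gives (2S,3S)-3-hydroxy-2-methyl-2-(3-methylbut-2-en-1-yl)cyclopentan-1-one F1, with the hydroxyl cis to the prenyl group as known for the allyl analogue. Mitsunobu inversion (4-nitrobenzoic acid, PPh3, DIAD) gives (1R,2S)-2-methyl-2-(3-methylbut-2-en-1-yl)-3-oxocyclopentyl 4-nitrobenzoate F2. Mild methanolysis (K2CO3, MeOH, 0 °C) gives (2S,3R)-3-hydroxy-2-methyl-2-(3-methylbut-2-en-1-yl)cyclopentan-1-one F3. Shi epoxidation as in step 8 gives (2S,3R)-2-{[(2R)-3,3-dimethyloxiran-2-yl]methyl}-3-hydroxy-2-methylcyclopentan-1-one F4. Camphorsulfonic acid closes it 6-endo at the tertiary epoxide carbon to (3R,4aS,7aR)-3-hydroxy-2,2,4a-trimethylhexahydrocyclopenta[b]pyran-5(2H)-one F5, and Et3SiOTf with 2,6-lutidine gives 15.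

Step 13 (alkyl–allyl Suzuki union). Beta-hydride elimination, or hydrolysis of the allyl chloride by the aqueous base, may compete. The fallback sets out from 18 and comes back at 20. Hydroboration with 9-BBN (through 19) and NaOH/H2O2 gives [(3R,4aR,5S,8aR)-2,2,4a,6-tetramethyl-3-(triethylsilyloxy)-3,4,4a,5,8,8a-hexahydro-2H-chromen-5-yl]methanol F6. PPh3, I2 and imidazole give (3R,4aR,5S,8aR)-5-(iodomethyl)-2,2,4a,6-tetramethyl-3-(triethylsilyloxy)-3,4,4a,5,8,8a-hexahydro-2H-chromene F7. Magnesium gives {[(3R,4aR,5S,8aR)-2,2,4a,6-tetramethyl-3-(triethylsilyloxy)-3,4,4a,5,8,8a-hexahydro-2H-chromen-5-yl]methyl}magnesium iodide F8, which is coupled with 10 under Li2CuCl4 catalysis (Kochi coupling) to give 20.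

Step 19 (nucleophilic epoxidation at the very hindered C5, then rearrangement). Hydroperoxide addition may be too slow, or the C5 cation may undergo a methyl shift. The fallback sets out from 26 and comes back at 28. Stoichiometric OsO4 in pyridine (then NaHSO3) adds to the C5=C6 bond from the face anti to the C10 methyl and gives the 5,6-cis-diol of 26, 5,6-dihydroxy-5,6-dihydro-26 F9. TsOH in wet acetone at 60 °C eliminates the tertiary 5-hydroxyl (beta to the C7 ketone) and hydrolyses the ketal, giving 28.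

**Further compounds**

F1 | step 9 | (2S,3S)-3-hydroxy-2-methyl-2-(3-methylbut-2-en-1-yl)cyclopentan-1-one | O=C1CC[C@H](O)[C@]1(C)CC=C(C)C
F2 | step 9 | (1R,2S)-2-methyl-2-(3-methylbut-2-en-1-yl)-3-oxocyclopentyl 4-nitrobenzoate | O=C1CC[C@@H](OC(=O)c2ccc(cc2)[N+](=O)[O-])[C@]1(C)CC=C(C)C
F3 | step 9 | (2S,3R)-3-hydroxy-2-methyl-2-(3-methylbut-2-en-1-yl)cyclopentan-1-one | O=C1CC[C@@H](O)[C@]1(C)CC=C(C)C
F4 | step 9 | (2S,3R)-2-{[(2R)-3,3-dimethyloxiran-2-yl]methyl}-3-hydroxy-2-methylcyclopentan-1-one | O=C1CC[C@@H](O)[C@]1(C)C[C@H]1OC1(C)C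
F5 | step 9 | (3R,4aS,7aR)-3-hydroxy-2,2,4a-trimethylhexahydrocyclopenta[b]pyran-5(2H)-one | O=C1CC[C@H]2OC(C)(C)[C@H](O)C[C@]12C
F6 | step 13 | [(3R,4aR,5S,8aR)-2,2,4a,6-tetramethyl-3-(triethylsilyloxy)-3,4,4a,5,8,8a-hexahydro-2H-chromen-5-yl]methanol | OC[C@H]1C(C)=CC[C@H]2OC(C)(C)[C@H](O[Si](CC)(CC)CC)C[C@]12C
F7 | step 13 | (3R,4aR,5S,8aR)-5-(iodomethyl)-2,2,4a,6-tetramethyl-3-(triethylsilyloxy)-3,4,4a,5,8,8a-hexahydro-2H-chromene | IC[C@H]1C(C)=CC[C@H]2OC(C)(C)[C@H](O[Si](CC)(CC)CC)C[C@]12C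
F8 | step 13 | {[(3R,4aR,5S,8aR)-2,2,4a,6-tetramethyl-3-(triethylsilyloxy)-3,4,4a,5,8,8a-hexahydro-2H-chromen-5-yl]methyl}magnesium iodide | I[Mg]C[C@H]1C(C)=CC[C@H]2OC(C)(C)[C@H](O[Si](CC)(CC)CC)C[C@]12C
F9 | step 19 | 5,6-cis-diol of 26 (both hydroxyls on the face anti to the C10 methyl) | CC1=C(CC[C@H]4[C@@H](C)CC[C@H]5OC(C)(C)C(=O)CC[C@]45C)[C@]2(C)CCC3(OCCO3)C(C)(C)[C@@]2(O)[C@H](O)C1=O
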